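Ring D is not attached by aryl ether coupling but grown on the ring C oxygen. Its C3–C4–C5 segment, with three adjacent oxygens, is a 1,3-dioxygenated acetone; C2, C1 and C6, with the ether oxygen on C1 between two CH carbons, are a 2-aryloxymalonaldehyde. One [3+3] double condensation of 1,3-bis(benzyloxy)acetone with the malonaldehyde forms C2–C3 and C5–C6 and delivers ring D as the C4 phenol. The precursor is the octabenzylated A–B–C triaryl diether carrying an O–CH(CHO)2 group on ring C, made by chloromalonate alkylation, reduction and oxidation. Benzyl ethers throughout allow a single final hydrogenolysis.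

Key step: step 13

Assumption (chemistry): the target has no stereocentre and its diaryl ether bonds rotate freely, so it is one achiral compound and no stereocontrol is needed.

Abbreviation: ArABC = 2,4,6-tris(benzyloxy)-3-{2,3-bis(benzyloxy)-5-[2,4,6-tris(benzyloxy)phenoxy]phenoxy}phenyl, i.e. the fully benzylated rings A–B–C bonded through the ring C carbon that will carry the oxygen to ring D.

Step 1
Reactants: 1 2,4,6-trihydroxybenzaldehyde
Product: 2 2,4,6-tris(benzyloxy)benzaldehyde
Conditions: BnBr (3.6 equiv), K2CO3, DMF, 70 °C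
Reagents that add atoms: benzyl bromide, BrCc1ccccc1
Why: Williamson ether synthesis in a dipolar aprotic solvent, where the formyl group lowers ring nucleophilicity enough to favour O- over C-benzylation and heating completes the hydrogen-bonded ortho hydroxyls.

Step 2
Reactants: 2 2,4,6-tris(benzyloxy)benzaldehyde
Product: 4 2,4,6-tris(benzyloxy)phenol, via 2,4,6-tris(benzyloxy)phenyl formate 3 (not isolated)
Conditions: mCPBA (1.1 equiv), CH2Cl2, 0 °C → rt; then MeOH, HCl (cat.), rt
Reagents that add atoms: 3-chloroperbenzoic acid (mCPBA), OOC(=O)c1cccc(Cl)c1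
Why: Baeyer–Villiger (Dakin-type) oxidation of an electron-rich benzaldehyde, in which the trialkoxyaryl group migrates to give the formate that acid-catalysed methanolysis cleaves to the phenol.

Step 3
Reactants: 5 5-bromo-2-hydroxybenzaldehyde
Product: 6 5-bromo-2-hydroxy-3-iodobenzaldehyde
Conditions: NIS, TsOH (cat.), MeCN, rt
Reagents that add atoms: N-iodosuccinimide, O=C1CCC(=O)N1I
Why: Electrophilic aromatic iodination, directed by the phenol to its only free ortho carbon (para is blocked by bromine) and by the formyl group meta to the same carbon.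

Step 4
Reactants: 6 5-bromo-2-hydroxy-3-iodobenzaldehyde
Product: 8 5-bromo-3-iodobenzene-1,2-diol, via 5-bromo-2-hydroxy-3-iodophenyl formate 7 (not isolated)
Conditions: 30% H2O2, NaOH, H2O/THF, 0 °C → rt; then aq. HCl
Reagents that add atoms: hydrogen peroxide, OO
Why: Dakin oxidation of an ortho-hydroxybenzaldehyde, in which hydroperoxide addition and aryl migration give the formate that is saponified in the same alkaline medium to the catechol.

Step 5
Reactants: 8 5-bromo-3-iodobenzene-1,2-diol
Product: 9 1,2-bis(benzyloxy)-5-bromo-3-iodobenzene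
Conditions: BnBr (2.3 equiv), K2CO3, DMF, 50 °C
Reagents that add atoms: benzyl bromide, BrCc1ccccc1
Why: Williamson ether synthesis on both catechol hydroxyls, leaving the two aryl halides untouched.

Step 6
Reactants: 4 2,4,6-tris(benzyloxy)phenol; 9 1,2-bis(benzyloxy)-5-bromo-3-iodobenzene
Product: 10 1,2-bis(benzyloxy)-5-bromo-3-[2,4,6-tris(benzyloxy)phenoxy]benzene (ring B–O–ring C bromide)
Conditions: CuI (10 mol%), picolinic acid (20 mol%), K3PO4, DMSO, 80 °C, Ar
Reagents that add atoms: none
Why: Ullmann-type copper-catalysed diaryl ether synthesis with a ligand system suited to ortho-substituted partners, in which C–I reacts much faster than C–Br, so the bromide is kept for step 8.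

Step 7
Reactants: 10 1,2-bis(benzyloxy)-5-bromo-3-[2,4,6-tris(benzyloxy)phenoxy]benzene
Product: 12 3-[2,3-bis(benzyloxy)-5-bromophenoxy]-2,4,6-tris(benzyloxy)benzaldehyde, via aryl iminium dichlorophosphate 11 (not isolated)
Conditions: POCl3, DMF, 0 °C → rt; then H2O, rt
Reagents that add atoms: N,N-dimethylformamide, CN(C)C=O; water, O
Why: Vilsmeier–Haack formylation at the most activated CH, the ring C carbon flanked by two benzyloxy groups and para to the third (the two ring C CH carbons are equivalent and brominated ring B is far less electron-rich), after which the formyl group deactivates ring C against a second attack.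

Step 8
Reactants: 12 3-[2,3-bis(benzyloxy)-5-bromophenoxy]-2,4,6-tris(benzyloxy)benzaldehyde; 4 2,4,6-tris(benzyloxy)phenol
Product: 13 ArABC–CHO, 2,4,6-tris(benzyloxy)-3-{2,3-bis(benzyloxy)-5-[2,4,6-tris(benzyloxy)phenoxy]phenoxy}benzaldehyde
Conditions: CuI (20 mol%), picolinic acid (40 mol%), K3PO4, DMSO, 100 °C, Ar
Reagents that add atoms: none
Why: Ullmann-type copper-catalysed diaryl ether synthesis at an aryl bromide whose two ortho positions are CH, tolerated by the non-enolisable aldehyde.

Step 9
Reactants: 13 ArABC–CHO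
Product: 15 ArABC–OH, 2,4,6-tris(benzyloxy)-3-{2,3-bis(benzyloxy)-5-[2,4,6-tris(benzyloxy)phenoxy]phenoxy}phenol, via ArABC formate 14 (not isolated)
Conditions: mCPBA (1.1 equiv), CH2Cl2, 0 °C; then MeOH, HCl (cat.), rt
Reagents that add atoms: 3-chloroperbenzoic acid (mCPBA), OOC(=O)c1cccc(Cl)c1
Why: Baeyer–Villiger oxidation followed by formate methanolysis as in step 2, with the 2,6-dialkoxyaryl group migrating readily and only a slight excess of peracid at 0 °C to spare the electron-rich rings.

Step 10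
Reactants: 15 ArABC–OH; 16 diethyl chloromalonate
Product: 17 diethyl 2-(ArABC-oxy)malonate
Conditions: K2CO3, DMF, 50 °C, Ar
Reagents that add atoms: none
Why: Williamson-type SN2 O-alkylation with a doubly activated secondary chloride, used as the malonaldehyde carbon unit at the ester oxidation level because a 2-halomalonaldehyde would merely be deprotonated by the phenoxide to an unreactive enolate, and as the chloride to limit halophilic attack.

Step 11
Reactants: 17 diethyl 2-(ArABC-oxy)malonate
Product: 18 2-(ArABC-oxy)propane-1,3-diol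
Conditions: LiAlH4, THF, 0 °C → rt; then H2O
Reagents that add atoms: none
Why: Hydride reduction of both esters to the primary alcohols, with aryl and benzyl ethers inert.

Step 12
Reactants: 18 2-(ArABC-oxy)propane-1,3-diol
Product: 19 2-(ArABC-oxy)malonaldehyde (present mainly as its enol, 3-hydroxy-2-(ArABC-oxy)acrolein)
Conditions: Dess–Martin periodinane (2.4 equiv), CH2Cl2, rt
Reagents that add atoms: none
Why: Dess–Martin oxidation of both primary alcohols under non-basic conditions, the dialdehyde being stabilised as its hydrogen-bonded enol.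

Step 13
Reactants: 19 2-(ArABC-oxy)malonaldehyde; 20 1,3-bis(benzyloxy)propan-2-one
Product: 22 2,6-bis(benzyloxy)-4-(ArABC-oxy)phenol (ring D with free C4–OH and benzyl ethers on C3 and C5), via cyclohexa-2,5-dienone tautomer 21 (not isolated)
Conditions: pyrrolidine (1 equiv), AcOH (2 equiv), 4 Å MS, toluene, 80 °C, Ar
Reagents that add atoms: none
Why: Pyrrolidinium acetate turns ketone 20 into its enamine and activates a formyl group of 19 as an iminium ion, so one α-carbon of 20 bonds to one formyl carbon (C3–C2) with loss of water; the second α-carbon then attacks the remaining formyl carbon (C5–C6), a second dehydration gives the 4H-cyclohexa-2,5-dienone 21, and its ring D C1–H moves to the carbonyl oxygen to give the aromatic phenol 22. The closest known reaction type is the [3+3] phenol annulation of malonaldehyde equivalents (nitromalonaldehyde, vinamidinium salts, hydroxymethylene ketones) with 1,3-disubstituted acetones, here run as a double aldol (Knoevenagel-type) condensation. Ring D is closed by a 6-(enolendo)-exo-trig intramolecular aldol addition of the second α-carbon to the pendant formyl group. No stereocentre is formed, since every sp3 carbon of the intermediates ends as an aromatic carbon. The step needs cross-condensation to beat ketone self-aldol and each partner to play one role only: 20 is symmetric with two equivalent α-CH2 groups, so there is no regiochemical choice, the only nucleophilic carbon of 19 is its fully substituted central carbon, whose adducts cannot dehydrate and revert, ketone self-aldol is reversible, and aromatisation makes the cross-product the irreversible sink. The weakly acidic amine buffer keeps 19 from resting as its unreactive enolate, and the aryloxy group on C1 is never β to a carbanion on the way, so it is not expelled.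

Step 14
Reactants: 22 2,6-bis(benzyloxy)-4-(ArABC-oxy)phenol
Product: 23 CNP0214481.0, the free decahydroxy tetramer
Conditions: H2 (1 atm), Pd(OH)2/C, THF/MeOH, rt
Reagents that add atoms: none
Why: Catalytic hydrogenolysis of all ten benzyl aryl ethers, which leaves the diaryl ether bonds intact; the product should be filtered and concentrated under argon because it is air-sensitive.

Compound list

1 | 2,4,6-trihydroxybenzaldehyde | O=Cc1c(O)cc(O)cc1O | starting material
2 | 2,4,6-tris(benzyloxy)benzaldehyde | O=Cc1c(OCc5ccccc5)cc(OCc5ccccc5)cc1OCc5ccccc5 | intermediate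
3 | 2,4,6-tris(benzyloxy)phenyl formate | O=COc1c(OCc5ccccc5)cc(OCc5ccccc5)cc1OCc5ccccc5 | intermediate (not isolated)
4 | 2,4,6-tris(benzyloxy)phenol | Oc1c(OCc5ccccc5)cc(OCc5ccccc5)cc1OCc5ccccc5 | intermediate
5 | 5-bromo-2-hydroxybenzaldehyde | O=Cc1cc(Br)ccc1O | starting material
6 | 5-bromo-2-hydroxy-3-iodobenzaldehyde | O=Cc1cc(Br)cc(I)c1O | intermediate
7 | 5-bromo-2-hydroxy-3-iodophenyl formate | O=COc1cc(Br)cc(I)c1O | intermediate (not isolated)
8 | 5-bromo-3-iodobenzene-1,2-diol | Oc1cc(Br)cc(I)c1O | intermediate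
9 | 1,2-bis(benzyloxy)-5-bromo-3-iodobenzene | Brc1cc(I)c(OCc5ccccc5)c(OCc5ccccc5)c1 | intermediate
10 | 1,2-bis(benzyloxy)-5-bromo-3-[2,4,6-tris(benzyloxy)phenoxy]benzene | Brc1cc(Oc2c(OCc5ccccc5)cc(OCc5ccccc5)cc2OCc5ccccc5)c(OCc5ccccc5)c(OCc5ccccc5)c1 | intermediate
11 | N-{3-[2,3-bis(benzyloxy)-5-bromophenoxy]-2,4,6-tris(benzyloxy)benzylidene}-N-methylmethanaminium dichlorophosphate | Brc1cc(Oc2c(OCc5ccccc5)c(C=[N+](C)C)c(OCc5ccccc5)cc2OCc5ccccc5)c(OCc5ccccc5)c(OCc5ccccc5)c1.[O-]P(=O)(Cl)Cl | intermediate (not isolated)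
12 | 3-[2,3-bis(benzyloxy)-5-bromophenoxy]-2,4,6-tris(benzyloxy)benzaldehyde | Brc1cc(Oc2c(OCc5ccccc5)c(C=O)c(OCc5ccccc5)cc2OCc5ccccc5)c(OCc5ccccc5)c(OCc5ccccc5)c1 | intermediate
13 | ArABC–CHO, 2,4,6-tris(benzyloxy)-3-{2,3-bis(benzyloxy)-5-[2,4,6-tris(benzyloxy)phenoxy]phenoxy}benzaldehyde | O=Cc1c(OCc5ccccc5)cc(OCc5ccccc5)c(Oc2cc(Oc3c(OCc5ccccc5)cc(OCc5ccccc5)cc3OCc5ccccc5)cc(OCc5ccccc5)c2OCc5ccccc5)c1OCc5ccccc5 | intermediate
14 | ArABC formate, 2,4,6-tris(benzyloxy)-3-{2,3-bis(benzyloxy)-5-[2,4,6-tris(benzyloxy)phenoxy]phenoxy}phenyl formate | O=COc1c(OCc5ccccc5)cc(OCc5ccccc5)c(Oc2cc(Oc3c(OCc5ccccc5)cc(OCc5ccccc5)cc3OCc5ccccc5)cc(OCc5ccccc5)c2OCc5ccccc5)c1OCc5ccccc5 | intermediate (not isolated)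
15 | ArABC–OH, 2,4,6-tris(benzyloxy)-3-{2,3-bis(benzyloxy)-5-[2,4,6-tris(benzyloxy)phenoxy]phenoxy}phenol | Oc1c(OCc5ccccc5)cc(OCc5ccccc5)c(Oc2cc(Oc3c(OCc5ccccc5)cc(OCc5ccccc5)cc3OCc5ccccc5)cc(OCc5ccccc5)c2OCc5ccccc5)c1OCc5ccccc5 | intermediate
16 | diethyl chloromalonate | CCOC(=O)C(Cl)C(=O)OCC | starting material
17 | diethyl 2-(ArABC-oxy)malonate | CCOC(=O)C(C(=O)OCC)Oc1c(OCc5ccccc5)cc(OCc5ccccc5)c(Oc2cc(Oc3c(OCc5ccccc5)cc(OCc5ccccc5)cc3OCc5ccccc5)cc(OCc5ccccc5)c2OCc5ccccc5)c1OCc5ccccc5 | intermediate
18 | 2-(ArABC-oxy)propane-1,3-diol | OCC(CO)Oc1c(OCc5ccccc5)cc(OCc5ccccc5)c(Oc2cc(Oc3c(OCc5ccccc5)cc(OCc5ccccc5)cc3OCc5ccccc5)cc(OCc5ccccc5)c2OCc5ccccc5)c1OCc5ccccc5 | intermediate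
19 | 2-(ArABC-oxy)malonaldehyde (drawn as the dialdehyde; mainly the enol) | O=CC(C=O)Oc1c(OCc5ccccc5)cc(OCc5ccccc5)c(Oc2cc(Oc3c(OCc5ccccc5)cc(OCc5ccccc5)cc3OCc5ccccc5)cc(OCc5ccccc5)c2OCc5ccccc5)c1OCc5ccccc5 | intermediate (key-step precursor)
20 | 1,3-bis(benzyloxy)propan-2-one | O=C(COCc1ccccc1)COCc1ccccc1 | starting material
21 | 2,6-bis(benzyloxy)-4-(ArABC-oxy)cyclohexa-2,5-dien-1-one | O=C4C(OCc5ccccc5)=CC(Oc1c(OCc5ccccc5)cc(OCc5ccccc5)c(Oc2cc(Oc3c(OCc5ccccc5)cc(OCc5ccccc5)cc3OCc5ccccc5)cc(OCc5ccccc5)c2OCc5ccccc5)c1OCc5ccccc5)C=C4OCc5ccccc5 | intermediate (not isolated)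
22 | 2,6-bis(benzyloxy)-4-(ArABC-oxy)phenol | Oc4c(OCc5ccccc5)cc(Oc1c(OCc5ccccc5)cc(OCc5ccccc5)c(Oc2cc(Oc3c(OCc5ccccc5)cc(OCc5ccccc5)cc3OCc5ccccc5)cc(OCc5ccccc5)c2OCc5ccccc5)c1OCc5ccccc5)cc4OCc5ccccc5 | intermediate (key-step product)
23 | CNP0214481.0 | Oc1cc(O)c(Oc2cc(O)c(O)c(Oc3c(O)cc(O)c(Oc4cc(O)c(O)c(O)c4)c3O)c2)c(O)c1 | target

Total step count: 14. Longest linear sequence: 12 steps (steps 3 to 14, from 5).

Steps most likely to fail

1. Step 13. The annulation may stall after the first C–C bond, or the ketone may be consumed by self-condensation before the weakly electrophilic malonaldehyde reacts. The fallback sets out from 19 and comes back at 22. Compound 19 would be condensed with pyrrolidine (2 equiv) and HBF4 in EtOH to the isolable vinamidinium salt 1-[(2Z)-3-(pyrrolidin-1-yl)-2-(ArABC-oxy)prop-2-en-1-ylidene]pyrrolidinium tetrafluoroborate F1. This pre-activated bis-electrophile would be added to the preformed potassium enolate of 20 (t-BuOK, THF, −20 °C → rt), and the same flask would then be warmed with AcOH so that the ring closes with loss of the second pyrrolidine to give 22. This is the stepwise vinamidinium–ketone annulation.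

2. Step 12. The double oxidation may stop at the β-hydroxy aldehyde, which can lose water or undergo retro-aldol cleavage, or the enolised product may be oxidised further at its central carbon. The fallback sets out from 15 and comes back at 19, building the dialdehyde without any oxidation. Phenol 15 would be O-alkylated with bromoacetaldehyde diethyl acetal (Cs2CO3, DMF, 110 °C) to 2-(ArABC-oxy)acetaldehyde diethyl acetal F2. The acetal would be hydrolysed (aq. HCl, THF) to 2-(ArABC-oxy)acetaldehyde F3. This would be aminomethylenated with tert-butoxybis(dimethylamino)methane (toluene, 60 °C) to (Z)-3-(dimethylamino)-2-(ArABC-oxy)prop-2-enal F4. The enaminal would be hydrolysed (aq. NaOH, EtOH; then acidification) to 19.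

3. Step 6. Coupling at the doubly ortho-flanked C–O bond may be slow enough for the unhindered bromide to compete, which would erode the iodide/bromide selectivity and give over-arylation or protodehalogenation. The fallback sets out from 9 and comes back at 10. Selective iodine–magnesium exchange on 9 (i-PrMgCl·LiCl, THF, −40 °C), a B(OMe)3 quench and acidic work-up would give [2,3-bis(benzyloxy)-5-bromophenyl]boronic acid F5. This would be joined to phenol 4 by Chan–Lam coupling (Cu(OAc)2, pyridine, 4 Å MS, CH2Cl2, air, rt), an oxidative copper(II) process at room temperature under which the aryl bromide is inert, to give 10.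

Further compounds

F1 | step 13 | 1-[(2Z)-3-(pyrrolidin-1-yl)-2-(ArABC-oxy)prop-2-en-1-ylidene]pyrrolidinium tetrafluoroborate | C1CCN(C1)/C=C(Oc1c(OCc5ccccc5)cc(OCc5ccccc5)c(Oc2cc(Oc3c(OCc5ccccc5)cc(OCc5ccccc5)cc3OCc5ccccc5)cc(OCc5ccccc5)c2OCc5ccccc5)c1OCc5ccccc5)/C=[N+]1CCCC1.F[B-](F)(F)F
F2 | step 12 | 2-(ArABC-oxy)acetaldehyde diethyl acetal | CCOC(OCC)COc1c(OCc5ccccc5)cc(OCc5ccccc5)c(Oc2cc(Oc3c(OCc5ccccc5)cc(OCc5ccccc5)cc3OCc5ccccc5)cc(OCc5ccccc5)c2OCc5ccccc5)c1OCc5ccccc5
F3 | step 12 | 2-(ArABC-oxy)acetaldehyde | O=CCOc1c(OCc5ccccc5)cc(OCc5ccccc5)c(Oc2cc(Oc3c(OCc5ccccc5)cc(OCc5ccccc5)cc3OCc5ccccc5)cc(OCc5ccccc5)c2OCc5ccccc5)c1OCc5ccccc5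
F4 | step 12 | (Z)-3-(dimethylamino)-2-(ArABC-oxy)prop-2-enal | CN(C)/C=C(Oc1c(OCc5ccccc5)cc(OCc5ccccc5)c(Oc2cc(Oc3c(OCc5ccccc5)cc(OCc5ccccc5)cc3OCc5ccccc5)cc(OCc5ccccc5)c2OCc5ccccc5)c1OCc5ccccc5)/C=O
F5 | step 6 | [2,3-bis(benzyloxy)-5-bromophenyl]boronic acid | OB(O)c1cc(Br)cc(OCc5ccccc5)c1OCc5ccccc5
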